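**Retrosynthetic overview**

1. Target 13 comes from apigenin 9 by peracetylation, selective removal of the 7-acetate, O-sulfonation of the freed 7-OH and aminolysis of the two remaining acetates.
2. Apigenin 9 comes from tri-O-benzyl flavone 8, and 8 from acid 6 by disconnection of C4–C4a. C4a of ring A is ortho to O1 and O5 and para to O7, so an acrylic acid chain already hung on O1 can acylate it and close pyranone ring C.
3. Acid 6 comes from ester 5, made by conjugate addition of phenol 4 (O1–C2 bond) to arylpropiolate 3, which is the Sonogashira product of 1 and 2 (C2–C1' bond).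
4. All three phenols travel as benzyl ethers, since a silyl ether on the ring B oxygen would be at risk in the hot phenoxide addition and the saponification. The 7/4' distinction is therefore made after ring closure, on the triacetate.
5. Ring order: rings A and B are bought as protected phenols; ring C is the only ring formed (step 4).

Key step: step 4

Assumption: aryl hydrogen sulfates are handled as salts, so 12 and 13 would be isolated as the pyridinium and ammonium salts; they are written as the neutral hydrogen sulfates, the form of the target formula.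

**Route**

Step 1
Reactants: 1 1-(benzyloxy)-4-iodobenzene; 2 ethyl propiolate
Product: 3 ethyl 3-[4-(benzyloxy)phenyl]prop-2-ynoate
Conditions: PdCl2(PPh3)2 (2 mol%), CuI (4 mol%), K2CO3 (2 equiv), THF, 60 °C, 2 added in portions
Reagents that add atoms: none
Why: Sonogashira coupling of an aryl iodide with a terminal ynoate, run with K2CO3 in place of an amine (which would add to the propiolate); the benzyl ether and the ester are inert.

Step 2
Reactants: 3 ethyl 3-[4-(benzyloxy)phenyl]prop-2-ynoate; 4 3,5-bis(benzyloxy)phenol
Product: 5 ethyl (2Z)-3-[3,5-bis(benzyloxy)phenoxy]-3-[4-(benzyloxy)phenyl]prop-2-enoate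
Conditions: K2CO3 (0.3 equiv), DMF, 80 °C
Reagents that add atoms: none
Why: Oxa-Michael addition of the phenoxide to C3 of the ynoate; DMF favours O- over C-attack of the ambident phenoxide, the benzyl ethers tolerate the heat, and anti protonation should give mainly the Z enol ether (any E isomer is carried on, since it equilibrates in step 4).

Step 3
Reactants: 5 ethyl (2Z)-3-[3,5-bis(benzyloxy)phenoxy]-3-[4-(benzyloxy)phenyl]prop-2-enoate
Product: 6 (2Z)-3-[3,5-bis(benzyloxy)phenoxy]-3-[4-(benzyloxy)phenyl]prop-2-enoic acid
Conditions: LiOH·H2O (3 equiv), THF/H2O 3:1, 40 °C; 1 M HCl to pH 3, 0 °C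
Reagents that add atoms: lithium hydroxide, [Li+].[OH-]
Why: Saponification, in which hydroxide attacks the ester carbonyl rather than the fully substituted C3 of the push–pull alkene (no alcohol co-solvent, so no alkoxide can exchange the aryloxy group); benzyl ethers are inert and the acid is liberated cold to avoid decarboxylation.

Step 4
Reactants: 6 (2Z)-3-[3,5-bis(benzyloxy)phenoxy]-3-[4-(benzyloxy)phenyl]prop-2-enoic acid
Product: 8 5,7-bis(benzyloxy)-2-[4-(benzyloxy)phenyl]-4H-chromen-4-one, via mixed trifluoroacetic anhydride 7 (not isolated)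
Conditions: (CF3CO)2O (2 equiv), CH2Cl2, 0 °C to rt; aq NaHCO3
Reagents that add atoms: trifluoroacetic anhydride, O=C(OC(=O)C(F)(F)F)C(F)(F)F (its trifluoroacetyl group is carried by intermediate 7 only and leaves again on ring closure; product 8 keeps no atom of it)
Why: Trifluoroacetic anhydride turns acid 6 into mixed anhydride 7, whose acyl carbon (the future C4) is attacked by the ring A carbon ortho to the aryloxy oxygen (the future C4a) in an intramolecular Friedel–Crafts acylation; loss of trifluoroacetate and then of a proton restores aromaticity and gives pyranone ring C. The closest known reaction type is the acid-mediated cyclization of 3-aryloxyacrylic and 3-aryloxycinnamic acids to chromones and flavones, run here under mild mixed-anhydride activation because C4a is ortho, ortho and para to three oxygens and needs no strong Lewis acid. Ring C closes in a 6-exo-trig mode at the anhydride carbonyl, whose C=O stays outside the new ring. No stereocenter is formed; the only geometric requirement is the Z double bond that holds the anhydride cis to the aryloxy group, and any E isomer should feed into it by acid-catalysed protonation at C2 and rotation of the push–pull alkene. Site selectivity comes from the mirror symmetry of the 3,5-bis(benzyloxy)phenoxy ring (both ortho carbons identical, the carbon between the benzyloxy groups out of reach), while attack by ring B would need a five-membered indenone closure from the E isomer onto a carbon meta to its only oxygen. The benzyl ethers should tolerate the brief contact with dilute trifluoroacetic acid, and loss of the O5 benzyl would be harmless because step 5 removes all three.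

Step 5
Reactants: 8 5,7-bis(benzyloxy)-2-[4-(benzyloxy)phenyl]-4H-chromen-4-one
Product: 9 apigenin, 5,7-dihydroxy-2-(4-hydroxyphenyl)-4H-chromen-4-one
Conditions: H2 (1 atm), Pd/C (10 wt% Pd), THF/MeOH 1:1, rt
Reagents that add atoms: none
Why: Hydrogenolysis of the three aryl benzyl ethers over palladium on carbon; the C2–C3 double bond of the 4-pyranone is a vinylogous ester and is reduced much more slowly, so the reaction is stopped once the ethers are gone.

Step 6
Reactants: 9 apigenin
Product: 10 apigenin triacetate, 5-acetoxy-2-(4-acetoxyphenyl)-4-oxo-4H-chromen-7-yl acetate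
Conditions: Ac2O (6 equiv), pyridine, DMAP (0.1 equiv), rt to 50 °C
Reagents that add atoms: acetic anhydride, CC(=O)OC(C)=O
Why: Acylation of all three phenols; DMAP catalysis and gentle heating are needed for the hydrogen-bonded 5-OH.

Step 7
Reactants: 10 apigenin triacetate
Product: 11 5-acetoxy-2-(4-acetoxyphenyl)-7-hydroxy-4H-chromen-4-one
Conditions: PhSH (1.5 equiv), imidazole (0.3 equiv), NMP, 0 °C
Reagents that add atoms: none
Why: Thiolate/imidazole transacylation removes the most activated aryl ester, the 7-acetate, whose phenoxide is para to the C4a acyl group and the best leaving group; this is a known selective 7-O-deacylation of peracylated flavones.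

Step 8
Reactants: 11 5-acetoxy-2-(4-acetoxyphenyl)-7-hydroxy-4H-chromen-4-one
Product: 12 5-acetoxy-2-(4-acetoxyphenyl)-4-oxo-4H-chromen-7-yl hydrogen sulfate
Conditions: SO3·pyridine (3 equiv), pyridine, rt to 40 °C; MeOH quench
Reagents that add atoms: sulfur trioxide–pyridine complex, O=S(=O)([O-])[n+]1ccccc1
Why: O-sulfonation of a phenol by the SO3·pyridine complex; the 7-OH is the only free hydroxyl, and pyridine as the sole base leaves the aryl acetates in place.

Step 9
Reactants: 12 5-acetoxy-2-(4-acetoxyphenyl)-4-oxo-4H-chromen-7-yl hydrogen sulfate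
Product: 13 apigenin 7-sulfate, 5-hydroxy-2-(4-hydroxyphenyl)-4-oxo-4H-chromen-7-yl hydrogen sulfate
Conditions: NH3 (7 M in MeOH), 0 °C to rt; evaporation, C18 desalting
Reagents that add atoms: none
Why: Aminolysis of the two aryl acetates by ammonia is fast at or below room temperature, while the aryl sulfate monoester anion is inert to base and nucleophiles and never meets acid.

**Compound list**

1 | 1-(benzyloxy)-4-iodobenzene | Ic1ccc(OCc2ccccc2)cc1 | starting material
2 | ethyl propiolate | C#CC(=O)OCC | starting material
3 | ethyl 3-[4-(benzyloxy)phenyl]prop-2-ynoate | CCOC(=O)C#Cc1ccc(OCc2ccccc2)cc1 | intermediate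
4 | 3,5-bis(benzyloxy)phenol | Oc1cc(OCc2ccccc2)cc(OCc2ccccc2)c1 | starting material
5 | ethyl (2Z)-3-[3,5-bis(benzyloxy)phenoxy]-3-[4-(benzyloxy)phenyl]prop-2-enoate | CCOC(=O)/C=C(\Oc1cc(OCc2ccccc2)cc(OCc2ccccc2)c1)c1ccc(OCc2ccccc2)cc1 | intermediate
6 | (2Z)-3-[3,5-bis(benzyloxy)phenoxy]-3-[4-(benzyloxy)phenyl]prop-2-enoic acid | OC(=O)/C=C(\Oc1cc(OCc2ccccc2)cc(OCc2ccccc2)c1)c1ccc(OCc2ccccc2)cc1 | intermediate
7 | (2Z)-3-[3,5-bis(benzyloxy)phenoxy]-3-[4-(benzyloxy)phenyl]prop-2-enoic trifluoroacetic anhydride | O=C(OC(=O)C(F)(F)F)/C=C(\Oc1cc(OCc2ccccc2)cc(OCc2ccccc2)c1)c1ccc(OCc2ccccc2)cc1 | intermediate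
8 | 5,7-bis(benzyloxy)-2-[4-(benzyloxy)phenyl]-4H-chromen-4-one | O=c1cc(-c2ccc(OCc3ccccc3)cc2)oc2cc(OCc3ccccc3)cc(OCc3ccccc3)c12 | intermediate
9 | apigenin, 5,7-dihydroxy-2-(4-hydroxyphenyl)-4H-chromen-4-one | O=c1cc(-c2ccc(O)cc2)oc2cc(O)cc(O)c12 | intermediate
10 | apigenin triacetate, 5-acetoxy-2-(4-acetoxyphenyl)-4-oxo-4H-chromen-7-yl acetate | CC(=O)Oc1ccc(-c2cc(=O)c3c(OC(C)=O)cc(OC(C)=O)cc3o2)cc1 | intermediate
11 | 5-acetoxy-2-(4-acetoxyphenyl)-7-hydroxy-4H-chromen-4-one | CC(=O)Oc1ccc(-c2cc(=O)c3c(OC(C)=O)cc(O)cc3o2)cc1 | intermediate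
12 | 5-acetoxy-2-(4-acetoxyphenyl)-4-oxo-4H-chromen-7-yl hydrogen sulfate | CC(=O)Oc1ccc(-c2cc(=O)c3c(OC(C)=O)cc(OS(=O)(=O)O)cc3o2)cc1 | intermediate
13 | apigenin 7-sulfate, 5-hydroxy-2-(4-hydroxyphenyl)-4-oxo-4H-chromen-7-yl hydrogen sulfate | O=c1cc(-c2ccc(O)cc2)oc2cc(OS(=O)(=O)O)cc(O)c12 | target

**Step count**

Total steps: 9. Longest linear sequence: 9 steps (1 → 3 → 5 → 6 → 8 → 9 → 10 → 11 → 12 → 13).

**Steps most likely to fail**

Step 4 (ring closure). The mixed anhydride may be consumed by other paths before it acylates C4a: acid-induced cleavage of the aryl vinyl ether, intermolecular trifluoroacetylation of ring A, or slow E-to-Z equilibration. The fallback closes ring C at O1–C2 instead of C4–C4a. It sets out from 4, which would be acetylated ortho to the hydroxyl (Ac2O, BF3·OEt2, Fries-type ortho acylation) to give 1-[2-hydroxy-4,6-bis(benzyloxy)phenyl]ethanone F1. Claisen–Schmidt condensation of this ketone with commercial 4-(benzyloxy)benzaldehyde (KOH, EtOH) should give (2E)-1-[2-hydroxy-4,6-bis(benzyloxy)phenyl]-3-[4-(benzyloxy)phenyl]prop-2-en-1-one F2. Oxidative cyclization of the 2'-hydroxychalcone (catalytic I2, DMSO, 120 °C) returns to the route at 8.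

Step 2 (conjugate addition). The ambident phenoxide may attack through a ring carbon and lactonise to a 4-arylcoumarin, or the addition to the electron-rich ynoate may be sluggish. The fallback replaces the Michael addition by a copper-mediated vinylic C–O coupling. It sets out from 3, which on hydroiodination (NaI, AcOH, 70 °C, anti addition) should give ethyl (2Z)-3-[4-(benzyloxy)phenyl]-3-iodoprop-2-enoate F3. Ullmann-type coupling of this vinyl iodide with 4 (CuI, N,N-dimethylglycine, Cs2CO3, dioxane, 90 °C) proceeds with retention at the double bond through a copper phenoxide, which enforces O-bonding, and returns to the route at 5.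

Step 8 (sulfation). Sulfation may stay incomplete, or acetyl groups may migrate or be lost while the polar salt is isolated. The fallback introduces the sulfate as a neutral, chromatographable diester. It sets out from 11, which with 2,2,2-trichloroethyl chlorosulfate (Et3N, DMAP, THF, 0 °C) should give 5-acetoxy-2-(4-acetoxyphenyl)-4-oxo-4H-chromen-7-yl 2,2,2-trichloroethyl sulfate F4. After purification on silica, reductive removal of the trichloroethyl group (Zn dust, HCO2NH4, MeOH, rt) returns to the route at 12; partial loss of acetate there does no harm, since step 9 removes both.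

**Further compounds**

F1 | step 4 | 1-[2-hydroxy-4,6-bis(benzyloxy)phenyl]ethanone | CC(=O)c1c(O)cc(OCc2ccccc2)cc1OCc1ccccc1
F2 | step 4 | (2E)-1-[2-hydroxy-4,6-bis(benzyloxy)phenyl]-3-[4-(benzyloxy)phenyl]prop-2-en-1-one | O=C(/C=C/c1ccc(OCc2ccccc2)cc1)c1c(O)cc(OCc2ccccc2)cc1OCc1ccccc1
F3 | step 2 | ethyl (2Z)-3-[4-(benzyloxy)phenyl]-3-iodoprop-2-enoate | CCOC(=O)/C=C(\I)c1ccc(OCc2ccccc2)cc1
F4 | step 8 | 5-acetoxy-2-(4-acetoxyphenyl)-4-oxo-4H-chromen-7-yl 2,2,2-trichloroethyl sulfate | CC(=O)Oc1ccc(-c2cc(=O)c3c(OC(C)=O)cc(OS(=O)(=O)OCC(Cl)(Cl)Cl)cc3o2)cc1
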